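**Retrosynthetic overview**
1. Target 21 ⇐ trans-selective C4 methylation of the dianion of the cis lactone acid 19, then ketal hydrolysis.
2. 19 ⇐ one-pot hydrogenation/hydrogenolysis of butenolide benzyl ester 18; H2 adds anti to the C2 chain and sets the 2,3-cis relationship.
3. 18 ⇐ cross-metathesis of two fragments of equal step count: chiral butenolide 17 (from pent-4-enal) and ketal alkene 7 (from dec-9-en-1-ol by acetoacetic ester synthesis).
4. 17 ⇐ the lactone, the only ring of the target, closed by intramolecular aldol addition of a bromoacetate-derived zinc enolate onto the neighbouring α-keto ester, then dehydration. The keto ester comes from an asymmetric diazoacetate aldol (sets C2), O-acylation and diazo oxidation.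
5. Ring order: the dioxolane (protecting ring) is made first in its own branch and removed last; the lactone ring forms in step 7.

Assumption: oxolane numbering is used (O1, C2 bears the chain, C3 the CO2H, C4 the CH3, C5 is the lactone C=O), and the sense of induction by ProPhenol in step 5 is to be established on the first run.

**Route**

Step 1
Reactants: 1 dec-9-en-1-ol
Product: 2 10-bromodec-1-ene
Conditions: CBr4, PPh3, CH2Cl2, 0 °C → rt
Reagents that add atoms: carbon tetrabromide, BrC(Br)(Br)Br
Why: Appel bromination, in which the oxyphosphonium of the primary alcohol is displaced by bromide (SN2) while the remote terminal alkene is untouched.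

Step 2
Reactants: 2 10-bromodec-1-ene; 3 ethyl acetoacetate
Product: 4 ethyl 2-acetyldodec-11-enoate
Conditions: NaOEt, NaI (cat.), EtOH, reflux (3 in 1.5-fold excess)
Reagents that add atoms: none
Why: Acetoacetic ester alkylation, in which the stabilised sodium enolate of 3 is C-alkylated by the unhindered primary bromide (SN2) and excess 3 suppresses dialkylation.

Step 3
Reactants: 4 ethyl 2-acetyldodec-11-enoate
Product: 6 tridec-12-en-2-one, via keto acid 5 (not isolated)
Conditions: 5% aq. NaOH, EtOH, rt; then aq. H2SO4 to pH 1, 80 °C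
Reagents that add atoms: none
Why: Ketonic hydrolysis of the acetoacetic ester, in which saponification gives the β-keto acid that loses CO2 through the six-membered transition state on acidification and warming.

Step 4
Reactants: 6 tridec-12-en-2-one
Product: 7 2-methyl-2-(undec-10-en-1-yl)-1,3-dioxolane
Conditions: HOCH2CH2OH, p-TsOH·H2O (cat.), toluene, reflux, Dean–Stark
Reagents that add atoms: ethylene glycol, OCCO
Why: Acid-catalysed ketalisation driven by azeotropic water removal masks the methyl ketone so that it survives the later hydrogenation and the strong-base enolate alkylation.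

Step 5
Reactants: 8 pent-4-enal; 9 benzyl diazoacetate
Product: 10 benzyl (3S)-2-diazo-3-hydroxyhept-6-enoate
Conditions: ProPhenol (5 mol%, whichever enantiomer leads to the (3S)-alcohol), Bu2Mg (10 mol%), cis-cyclopentane-1,2-diol (5 mol%), THF, −20 °C
Reagents that add atoms: none
Why: Catalytic asymmetric aldol addition of the diazoacetate (dinuclear Mg–ProPhenol catalyst) forms the future oxolane C2–C3 bond and sets the single carbinol stereocentre (3S) by catalyst control.

Step 6
Reactants: 10 benzyl (3S)-2-diazo-3-hydroxyhept-6-enoate; 11 bromoacetyl bromide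
Product: 12 benzyl (3S)-3-[(bromoacetyl)oxy]-2-diazohept-6-enoate
Conditions: pyridine, CH2Cl2, −20 → 0 °C
Reagents that add atoms: none
Why: O-Acylation of the secondary alcohol by the acid bromide (nucleophilic acyl substitution, pyridine as HBr scavenger) installs the two-carbon enolate precursor, and the acceptor-substituted diazo group tolerates these buffered conditions.

Step 7
Reactants: 12 benzyl (3S)-3-[(bromoacetyl)oxy]-2-diazohept-6-enoate
Product: 15 benzyl (2S)-2-(but-3-en-1-yl)-3-hydroxy-5-oxooxolane-3-carboxylate (both C3 epimers), via keto ester 13 (not isolated), via zinc enolate 14 (not isolated)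
Conditions: DMDO (1.05 equiv), acetone–CH2Cl2, −20 °C; evaporate; then Zn dust (TMSCl-activated), THF, 0 °C → rt; cold 0.5 M HCl
Reagents that add atoms: dimethyldioxirane, CC1(C)OO1
Why: Oxygen transfer from dimethyldioxirane to the diazo carbon (loss of N2) unmasks the α-keto ester without base, and zinc insertion into the C–Br bond then gives a Reformatsky enolate that adds 5-exo to the adjacent, highly electrophilic ketone (intramolecular Reformatsky-type aldol addition) to close the lactone ring, so the C2 stereocentre never meets base and the new carbinol centre is erased in step 8.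

Step 8
Reactants: 15 benzyl (2S)-2-(but-3-en-1-yl)-3-hydroxy-5-oxooxolane-3-carboxylate
Product: 17 benzyl (2S)-2-(but-3-en-1-yl)-5-oxo-2,5-dihydrofuran-3-carboxylate, via chlorosulfite 16 (not isolated)
Conditions: SOCl2, pyridine, CH2Cl2, −10 → 0 °C
Reagents that add atoms: none
Why: Dehydration of the tertiary β-hydroxy lactone through its chlorosulfite, in which pyridine removes the acidic C4–H next to the lactone carbonyl (E2/E1cB-type elimination), so both C3 epimers converge on the conjugated butenolide and the weak base leaves C2 intact.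

Step 9
Reactants: 17 benzyl (2S)-2-(but-3-en-1-yl)-5-oxo-2,5-dihydrofuran-3-carboxylate; 7 2-methyl-2-(undec-10-en-1-yl)-1,3-dioxolane
Product: 18 benzyl (2S)-2-[13-(2-methyl-1,3-dioxolan-2-yl)tridec-3-en-1-yl]-5-oxo-2,5-dihydrofuran-3-carboxylate (E/Z mixture)
Conditions: second-generation Grubbs catalyst RuCl2(=CHPh)(H2IMes)(PCy3) (5 mol%), 7 (3 equiv), CH2Cl2, 40 °C
Reagents that add atoms: none
Why: Olefin cross-metathesis between two unhindered terminal alkenes, driven by loss of ethene and by excess 7, while the electron-poor trisubstituted ring alkene is inert to the ruthenium carbene.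

Step 10
Reactants: 18 benzyl (2S)-2-[13-(2-methyl-1,3-dioxolan-2-yl)tridec-3-en-1-yl]-5-oxo-2,5-dihydrofuran-3-carboxylate
Product: 19 (2S,3S)-2-[13-(2-methyl-1,3-dioxolan-2-yl)tridecyl]-5-oxooxolane-3-carboxylic acid
Conditions: H2 (3 bar), 10% Pd/C, EtOAc, rt
Reagents that add atoms: none
Why: Heterogeneous catalytic hydrogenation saturates the chain alkene, cleaves the benzyl ester by hydrogenolysis and adds H2 syn to the butenolide face anti to the C2 chain, which places the C3 carboxyl cis to the chain (2S,3S).

Step 11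
Reactants: 19 (2S,3S)-2-[13-(2-methyl-1,3-dioxolan-2-yl)tridecyl]-5-oxooxolane-3-carboxylic acid
Product: 21 (2S,3S,4S)-4-methyl-5-oxo-2-(14-oxopentadecyl)oxolane-3-carboxylic acid, via ketal acid 20 (not isolated)
Conditions: NaN(SiMe3)2 (2.3 equiv), THF, −78 °C; MeI (4 equiv), −78 → −20 °C; then 2 M HCl, THF, rt
Reagents that add atoms: iodomethane, CI; water, O
Why: Alkylation of the carboxylate/lactone-enolate dianion with MeI occurs on the face anti to the C3 carboxylate and the C2 chain, giving the 3,4-trans (4S) methyl group, and the acidic work-up hydrolyses the dioxolane to release the methyl ketone.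

**Compound list**
1 | dec-9-en-1-ol | OCCCCCCCCC=C | starting material
2 | 10-bromodec-1-ene | BrCCCCCCCCC=C | intermediate
3 | ethyl acetoacetate (ethyl 3-oxobutanoate) | CCOC(=O)CC(C)=O | starting material
4 | ethyl 2-acetyldodec-11-enoate (racemic) | CCOC(=O)C(CCCCCCCCC=C)C(C)=O | intermediate
5 | 2-acetyldodec-11-enoic acid (racemic) | CC(=O)C(CCCCCCCCC=C)C(=O)O | intermediate (not isolated)
6 | tridec-12-en-2-one | CC(=O)CCCCCCCCCC=C | intermediate
7 | 2-methyl-2-(undec-10-en-1-yl)-1,3-dioxolane | CC1(CCCCCCCCCC=C)OCCO1 | intermediate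
8 | pent-4-enal | C=CCCC=O | starting material
9 | benzyl diazoacetate | [N-]=[N+]=CC(=O)OCc1ccccc1 | starting material
10 | benzyl (3S)-2-diazo-3-hydroxyhept-6-enoate | C=CCC[C@H](O)C(=[N+]=[N-])C(=O)OCc1ccccc1 | intermediate
11 | bromoacetyl bromide | BrCC(Br)=O | starting material
12 | benzyl (3S)-3-[(bromoacetyl)oxy]-2-diazohept-6-enoate | C=CCC[C@H](OC(=O)CBr)C(=[N+]=[N-])C(=O)OCc1ccccc1 | intermediate
13 | benzyl (3S)-3-[(bromoacetyl)oxy]-2-oxohept-6-enoate | C=CCC[C@H](OC(=O)CBr)C(=O)C(=O)OCc1ccccc1 | intermediate (not isolated)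
14 | benzyl (3S)-3-{[(bromozincio)acetyl]oxy}-2-oxohept-6-enoate (Reformatsky enolate, drawn C-bound) | C=CCC[C@H](OC(=O)C[Zn]Br)C(=O)C(=O)OCc1ccccc1 | intermediate (not isolated)
15 | benzyl (2S)-2-(but-3-en-1-yl)-3-hydroxy-5-oxooxolane-3-carboxylate (both C3 epimers) | C=CCC[C@@H]1OC(=O)CC1(O)C(=O)OCc2ccccc2 | intermediate
16 | benzyl (2S)-2-(but-3-en-1-yl)-3-[(chlorosulfinyl)oxy]-5-oxooxolane-3-carboxylate | C=CCC[C@@H]1OC(=O)CC1(OS(Cl)=O)C(=O)OCc2ccccc2 | intermediate (not isolated)
17 | benzyl (2S)-2-(but-3-en-1-yl)-5-oxo-2,5-dihydrofuran-3-carboxylate | C=CCC[C@@H]1OC(=O)C=C1C(=O)OCc2ccccc2 | intermediate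
18 | benzyl (2S)-2-[13-(2-methyl-1,3-dioxolan-2-yl)tridec-3-en-1-yl]-5-oxo-2,5-dihydrofuran-3-carboxylate (E/Z mixture) | CC1(CCCCCCCCCC=CCC[C@@H]2OC(=O)C=C2C(=O)OCc3ccccc3)OCCO1 | intermediate
19 | (2S,3S)-2-[13-(2-methyl-1,3-dioxolan-2-yl)tridecyl]-5-oxooxolane-3-carboxylic acid | CC1(CCCCCCCCCCCCC[C@@H]2OC(=O)C[C@@H]2C(=O)O)OCCO1 | intermediate
20 | (2S,3S,4S)-4-methyl-2-[13-(2-methyl-1,3-dioxolan-2-yl)tridecyl]-5-oxooxolane-3-carboxylic acid | CC1(CCCCCCCCCCCCC[C@@H]2OC(=O)[C@@H](C)[C@@H]2C(=O)O)OCCO1 | intermediate (not isolated)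
21 | (2S,3S,4S)-4-methyl-5-oxo-2-(14-oxopentadecyl)oxolane-3-carboxylic acid | CC(=O)CCCCCCCCCCCCC[C@@H]1OC(=O)[C@@H](C)[C@@H]1C(=O)O | target

**Step count**
Total step count: 11 (steps 1–4 for fragment 7, steps 5–8 for fragment 17, steps 9–11 after the union).
Longest linear sequence: 7 steps (5 → 11 from 8 and 9; the branch 1 → 4, 9 → 11 is equally long), i.e. 7/11 of the total.

**Three steps most likely to fail**

Step 5 is the first risk: unbranched aldehydes give lower enantioselectivity in this aldol than branched or aromatic ones, and self-aldol of 8 competes. The fallback sets out from 8 and 9 and comes back at 10. A DBU-catalysed aldol in MeCN gives racemic benzyl 2-diazo-3-hydroxyhept-6-enoate F1, and oxidation with IBX in DMSO gives benzyl 2-diazo-3-oxohept-6-enoate F2. Reduction of F2 with an (S)-selective ketoreductase (NADP+, i-PrOH as hydride source, pH 7 buffer, 30 °C) returns 10. The stereocentre is then set by enzymatic ketone reduction instead of by the C–C bond-forming step.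

Step 7 is the second risk: keto ester 13 can hydrate, enolise at C3 or be reduced by zinc at the activated ketone, and excess DMDO would epoxidise the terminal alkene. The fallback sets out from 10 and comes back at 17, bypassing 12–16. Esterification of 10 with (diethoxyphosphoryl)acetic acid (DCC, DMAP cat., CH2Cl2, 0 °C) gives benzyl (3S)-2-diazo-3-{[(diethoxyphosphoryl)acetyl]oxy}hept-6-enoate F3. Oxidation with DMDO as before gives benzyl (3S)-3-{[(diethoxyphosphoryl)acetyl]oxy}-2-oxohept-6-enoate F4. LiCl and i-Pr2NEt in MeCN at 0 °C then close the ring by intramolecular Horner–Wadsworth–Emmons olefination and deliver butenolide 17 directly.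

Step 11 is the third risk: the dianion may form incompletely, over-methylate, or alkylate with poor facial selectivity. The fallback sets out from 19 and comes back at 20. Carboxylation of 19 at C4 with MeOMgOCO2Me in DMF at 130 °C gives (2S,3S)-2-[13-(2-methyl-1,3-dioxolan-2-yl)tridecyl]-5-oxooxolane-3,4-dicarboxylic acid F5, used crude. Treatment with aqueous CH2O, N-methylaniline, NaOAc and AcOH (decarboxylative Mannich/elimination) gives (2S,3S)-4-methylidene-2-[13-(2-methyl-1,3-dioxolan-2-yl)tridecyl]-5-oxooxolane-3-carboxylic acid F6. Hydrogenation (H2, Pd/C, EtOAc) from the open face gives the all-cis (2S,3S,4R)-4-methyl-2-[13-(2-methyl-1,3-dioxolan-2-yl)tridecyl]-5-oxooxolane-3-carboxylic acid F7. Thermodynamic equilibration of C4 with KOt-Bu in t-BuOH/THF (the carboxylate protects C3) gives the 3,4-trans acid 20, and the acidic work-up of step 11 then gives 21.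

**Further compounds**
F1 | step 5 | benzyl 2-diazo-3-hydroxyhept-6-enoate (racemic) | C=CCCC(O)C(=[N+]=[N-])C(=O)OCc1ccccc1
F2 | step 5 | benzyl 2-diazo-3-oxohept-6-enoate | C=CCCC(=O)C(=[N+]=[N-])C(=O)OCc1ccccc1
F3 | step 7 | benzyl (3S)-2-diazo-3-{[(diethoxyphosphoryl)acetyl]oxy}hept-6-enoate | C=CCC[C@H](OC(=O)CP(=O)(OCC)OCC)C(=[N+]=[N-])C(=O)OCc1ccccc1
F4 | step 7 | benzyl (3S)-3-{[(diethoxyphosphoryl)acetyl]oxy}-2-oxohept-6-enoate | C=CCC[C@H](OC(=O)CP(=O)(OCC)OCC)C(=O)C(=O)OCc1ccccc1
F5 | step 11 | (2S,3S)-2-[13-(2-methyl-1,3-dioxolan-2-yl)tridecyl]-5-oxooxolane-3,4-dicarboxylic acid (C4 epimers) | CC1(CCCCCCCCCCCCC[C@@H]2OC(=O)C(C(=O)O)[C@@H]2C(=O)O)OCCO1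
F6 | step 11 | (2S,3S)-4-methylidene-2-[13-(2-methyl-1,3-dioxolan-2-yl)tridecyl]-5-oxooxolane-3-carboxylic acid | CC1(CCCCCCCCCCCCC[C@@H]2OC(=O)C(=C)[C@@H]2C(=O)O)OCCO1
F7 | step 11 | (2S,3S,4R)-4-methyl-2-[13-(2-methyl-1,3-dioxolan-2-yl)tridecyl]-5-oxooxolane-3-carboxylic acid | CC1(CCCCCCCCCCCCC[C@@H]2OC(=O)[C@H](C)[C@@H]2C(=O)O)OCCO1
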